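**Strategy.** Ring C is opened across C8–C14 and C9–C11 by an intramolecular Diels–Alder reaction that uses the oxygen on C1 of ring A as a traceless tether. In the target, O-1 sits on the same face of the spiro δ-lactone (ring B) as C11, two atoms (C1, C10) away from C9. A crotonate on O-1, as its silyl dienolate, therefore adds across the lactone C8=C9 bond from that face alone. One operation forms both bonds, the C8 quaternary centre and C9. The C11 silyl ketal then collapses to a C11-ketone enone and returns O-1 as the alcohol. The precursor is an α,β-unsaturated spiro-lactone carrying a 2-bromoallyl group on C8 and the O-1 crotonate.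

Key step: step 12

Remark: all intermediates are numbered as in the ent-kaurane skeleton of the target (C1–C20); O-1, O-6 and O-11 are the oxygens on those carbons.

Step 1
Reactants: 1 4,4-dimethylcyclohex-2-en-1-one
Product: 2 (2R,3S)-2-[(dimethylamino)methyl]-3-{[dimethyl(propan-2-yloxy)silyl]methyl}-4,4-dimethylcyclohexan-1-one
Conditions: iPrOMe2SiCH2MgCl, CuBr·SMe2 (5 mol %), 1-[2-(diphenylphosphanyl)ferrocenyl]ethyl(dicyclohexyl)phosphane (Josiphos ligand, 6 mol %), t-BuOMe, −78 °C; then Me2N=CH2+ I−, THF, −78 → 0 °C
Reagents that add atoms: (isopropoxydimethylsilyl)methylmagnesium chloride CC(C)O[Si](C)(C)C[Mg]Cl; Eschenmoser's salt C[N+](C)=C.[I-]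
Why: Copper-catalysed asymmetric conjugate addition of a Grignard reagent sets C5 under ligand control (the ligand enantiomer is chosen to give the 3S centre of 2, which is C5 R in the target), and the magnesium enolate, formed only toward C10, is trapped anti to the new side chain in a Mannich reaction that places the future C20.

Step 2
Reactants: 2 Mannich base
Product: 4 (3R)-3-{[dimethyl(propan-2-yloxy)silyl]methyl}-4,4-dimethyl-2-methylidenecyclohexan-1-one, via trimethylammonium iodide 3 (not isolated)
Conditions: MeI, CH2Cl2, rt; then NaHCO3 (aq), CH2Cl2, rt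
Reagents that add atoms: none
Why: Quaternisation followed by Hofmann-type E1cB elimination of trimethylamine unveils the exocyclic enone without touching C5; the enone is used at once because 2-methylidene ketones dimerise.

Step 3
Reactants: 4 exocyclic enone
Product: 5 (1S,3R)-3-{[dimethyl(propan-2-yloxy)silyl]methyl}-4,4-dimethyl-2-methylidenecyclohexan-1-ol
Conditions: NaBH4, CeCl3·7H2O, MeOH, −78 °C
Reagents that add atoms: none
Why: Luche 1,2-reduction, in which hydride should reach C1 from the face opposite the pseudo-axial C5 side chain so that O-1 ends cis to C6 (1,3-cis).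

Step 4
Reactants: 5 allylic alcohol
Product: 6 (1S,3R)-3-(hydroxymethyl)-4,4-dimethyl-2-methylidenecyclohexan-1-ol
Conditions: H2O2 (30 %), KF, KHCO3, THF/MeOH, rt
Reagents that add atoms: hydrogen peroxide OO
Why: Tamao oxidation replaces the alkoxysilyl group by hydroxyl on the same carbon and leaves both stereocentres and the allylic alcohol unchanged.

Step 5
Reactants: 6 diol
Product: 8 bis-silyl ether (O-1 triethylsilyl and O-6 tert-butyldiphenylsilyl), via mono-TBDPS ether 7 (not isolated)
Conditions: t-BuPh2SiCl, imidazole, DMF, 0 °C; then Et3SiCl, DMAP, rt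
Reagents that add atoms: tert-butyl(chloro)diphenylsilane CC(C)(C)[Si](Cl)(c1ccccc1)c1ccccc1; chlorotriethylsilane CC[Si](Cl)(CC)CC
Why: Sequential silylation exploits the higher reactivity of the primary alcohol toward the bulky silyl chloride, so that O-6 carries the robust and O-1 the acid-labile silyl group.

Step 6
Reactants: 8 bis-silyl ether
Product: 9 spiro-epoxide (C10–C20 oxirane) of 8
Conditions: mCPBA, NaHCO3, CH2Cl2, 0 °C
Reagents that add atoms: 3-chloroperbenzoic acid OOC(=O)c1cccc(Cl)c1
Why: Prilezhaev epoxidation of the 1,1-disubstituted alkene; the configuration of the new spiro carbon is irrelevant because C10 becomes a planar radical in step 7.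

Step 7
Reactants: 9 spiro-epoxide
Product: 10 saturated spiro δ-lactone (C7 carbonyl, O–C20, C8H2, C9H2; C9 trans to C6 and O-1)
Conditions: Cp2TiCl2 (20 mol %), Zn, 2,4,6-collidine·HCl, CF3CH2O2CCH=CH2, THF, rt
Reagents that add atoms: 2,2,2-trifluoroethyl acrylate C=CC(=O)OCC(F)(F)F
Why: Titanocene-catalysed reductive epoxide opening gives the tertiary C10 radical, whose Giese addition to the acrylate should occur on the face opposite the axial C4 methyl group and thereby set C10 with C9 trans to C6 and O-1, after which the primary titanium alkoxide lactonises onto the activated ester.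

Step 8
Reactants: 10 spiro-lactone
Product: 11 C8-(2-bromoprop-2-enyl) spiro-lactone (C8 epimers)
Conditions: LiN(iPr)2, THF, −78 °C; CH2=C(Br)CH2Br, DMPU, −78 → −30 °C
Reagents that add atoms: 2,3-dibromopropene C=C(Br)CBr
Why: Alkylation of the lactone lithium enolate at the allylic bromide (SN2) introduces C15–C17; the new C8 centre is inconsequential because it is planarised in step 9.

Step 9
Reactants: 11 alkylated lactone
Product: 13 α,β-unsaturated spiro-lactone (C8=C9) carrying the 2-bromoallyl group on C8, via alpha-phenylselanyl lactone 12 (not isolated)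
Conditions: LiN(iPr)2, THF, −78 °C; PhSeBr; then H2O2 (30 %), pyridine, CH2Cl2, 0 °C
Reagents that add atoms: none
Why: Alpha-selenenylation of the enolate and selenoxide syn-elimination toward the ring C9–H should give the endocyclic C8=C9 lactone, the conjugated trisubstituted ring alkene being favoured over the exocyclic one.

Step 10
Reactants: 13 unsaturated lactone
Product: 14 O-1 alcohol of 13
Conditions: PPTS, MeOH, 0 °C → rt
Reagents that add atoms: none
Why: Acid-catalysed methanolysis removes the triethylsilyl ether far faster than the tert-butyldiphenylsilyl ether, freeing only O-1.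

Step 11
Reactants: 14 alcohol
Product: 15 O-1 (E)-but-2-enoate of 14
Conditions: (E)-crotonic anhydride, DMAP, Et3N, CH2Cl2, rt
Reagents that add atoms: (E)-but-2-enoic anhydride C/C=C/C(=O)OC(=O)/C=C/C
Why: DMAP-catalysed acylation of the hindered secondary alcohol; partial deconjugation of the crotonate would be harmless because both isomers give the same dienolate.

Step 12
Reactants: 15 crotonate
Product: 18 cyclohexenone diol (ring C closed; C11 ketone, C12=C13, free O-1 and O-6 alcohols, 2-bromoallyl on C8), via silyl dienolate 16 (not isolated), via cyclic silyl ketal adduct 17 (not isolated)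
Conditions: TBSOTf (1.1 equiv), Et3N (3 equiv), CH2Cl2, −78 → 0 °C; then toluene, 150 °C (sealed tube); then HF·pyridine, THF, 0 °C → rt
Reagents that add atoms: none
Why: Soft enolisation converts the crotonate into the 1-alkoxy-1-silyloxy diene 16, which on heating should undergo a concerted, asynchronous intramolecular Diels–Alder reaction of normal electron demand with the lactone C8=C9 bond; the closest known reaction type is the Diels–Alder reaction of ester-derived vinylketene silyl acetals, here run intramolecularly through the three-atom tether O-1–C1–C10. Two rings close: ring C by the [4+2] event itself, and a five-membered cyclic ketal (O-1, C1, C10, C9, C11) in the fused mode that a three-atom tether enforces. C9 is set by the tether, because the diene hangs from the equatorial O-1 and can reach only the lactone face syn to C1, and the C8 quaternary centre follows from suprafacial addition, which puts C14 cis to C11 and leaves the bromoallyl arm on the opposite face; C11 is a ketal carbon whose configuration is erased. The step needs fused rather than bridged regiochemistry against the electronic bias of the diene (secured by the short tether), cycloaddition rather than Mukaiyama–Michael attack through C12 (secured by the singly activated dienophile and amine-buffered thermal conditions without added Lewis acid), and the ketene acetal isomer with the tether oxygen on the outside (the other isomer is expected to equilibrate by silyl transfer at 150 °C). Fluoride then cleaves the silyl ketal 17, which collapses to the C11 ketone conjugated with C12=C13 and frees O-1, and it removes the silyl ether on O-6 in the same pot.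

Step 13
Reactants: 18 cyclohexenone diol
Product: 19 O-1,O-6-diacetate of 18
Conditions: Ac2O, pyridine, DMAP, CH2Cl2, rt
Reagents that add atoms: acetic anhydride CC(=O)OC(C)=O
Why: DMAP-catalysed acetylation installs both acetates of the target while the C11 oxygen is still a ketone and cannot compete.

Step 14
Reactants: 19 bromoallyl enone
Product: 20 tetracyclic 11-ketone (6,7-seco-ent-kaur-16-ene 7,20-lactone, 1,6-diacetate, C15H2)
Conditions: Bu3SnH, AIBN, benzene, 80 °C (slow addition)
Reagents that add atoms: none
Why: Tin hydride-mediated 5-exo-trig cyclisation of the C16 vinyl radical onto the enone beta-carbon C13 (polarity-matched radical conjugate addition) closes ring D, and the two-atom tether from C8 can deliver C16 only to the face on which C15 already sits, which sets C13.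

Step 15
Reactants: 20 11-ketone
Product: 21 11β-alcohol (15-deoxo-Rabdosin B)
Conditions: SmI2, iPrOH, THF/HMPA, 0 °C
Reagents that add atoms: none
Why: Single-electron reduction of the ketone by SmI2 with protonation of the ketyl under thermodynamic control should give the pseudo-equatorial alcohol, which in the boat-shaped ring C of these spiro-lactones is expected to be the 11β epimer of the target.

Step 16
Reactants: 21 11β-alcohol
Product: 22 11,15-diol (15-hydroxy, either C15 epimer)
Conditions: SeO2 (cat.), t-BuOOH, CH2Cl2, rt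
Reagents that add atoms: selenium dioxide O=[Se]=O (catalytic oxygen carrier); tert-butyl hydroperoxide CC(C)(C)OO (terminal oxidant)
Why: SeO2-mediated allylic oxidation (ene reaction then [2,3]-sigmatropic shift) functionalises C15, the only allylic position that is not a bridgehead; the C15 configuration is irrelevant.

Step 17
Reactants: 22 diol
Product: 23 Rabdosin B
Conditions: MnO2, CH2Cl2, rt
Reagents that add atoms: none
Why: MnO2 oxidises only the allylic C15 alcohol and leaves the saturated C11 alcohol, completing the alpha-methylene cyclopentanone.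

**Compound list**

1 | 4,4-dimethylcyclohex-2-en-1-one | O=C1C=CC(C)(C)CC1 | starting material
2 | (2R,3S)-2-[(dimethylamino)methyl]-3-{[dimethyl(propan-2-yloxy)silyl]methyl}-4,4-dimethylcyclohexan-1-one (2,3-trans) | CN(C)C[C@@H]1C(=O)CCC(C)(C)[C@H]1C[Si](C)(C)OC(C)C | intermediate
3 | trimethylammonium iodide of 2 | C[N+](C)(C)C[C@@H]1C(=O)CCC(C)(C)[C@H]1C[Si](C)(C)OC(C)C.[I-] | intermediate
4 | (3R)-3-{[dimethyl(propan-2-yloxy)silyl]methyl}-4,4-dimethyl-2-methylidenecyclohexan-1-one | C=C1C(=O)CCC(C)(C)[C@H]1C[Si](C)(C)OC(C)C | intermediate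
5 | (1S,3R)-3-{[dimethyl(propan-2-yloxy)silyl]methyl}-4,4-dimethyl-2-methylidenecyclohexan-1-ol (1,3-cis) | C=C1[C@@H](O)CCC(C)(C)[C@H]1C[Si](C)(C)OC(C)C | intermediate
6 | (1S,3R)-3-(hydroxymethyl)-4,4-dimethyl-2-methylidenecyclohexan-1-ol | C=C1[C@@H](O)CCC(C)(C)[C@H]1CO | intermediate
7 | O-6 tert-butyldiphenylsilyl ether of 6 | C=C1[C@@H](O)CCC(C)(C)[C@H]1CO[Si](c2ccccc2)(c2ccccc2)C(C)(C)C | intermediate
8 | O-1 triethylsilyl, O-6 tert-butyldiphenylsilyl bis-ether of 6 | C=C1[C@@H](O[Si](CC)(CC)CC)CCC(C)(C)[C@H]1CO[Si](c2ccccc2)(c2ccccc2)C(C)(C)C | intermediate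
9 | C10–C20 spiro-epoxide of 8 (either configuration at the spiro carbon) | C1OC12[C@@H](O[Si](CC)(CC)CC)CCC(C)(C)[C@H]2CO[Si](c3ccccc3)(c3ccccc3)C(C)(C)C | intermediate
10 | saturated spiro δ-lactone (C7(=O)–O–C20; C8H2, C9H2); C10 as in the target, C20 cis and C9 trans to O-1 and C6 | O=C1CC[C@]2(CO1)[C@@H](O[Si](CC)(CC)CC)CCC(C)(C)[C@H]2CO[Si](c3ccccc3)(c3ccccc3)C(C)(C)C | intermediate
11 | C8-(2-bromoprop-2-enyl) derivative of 10 (C8 epimers) | C=C(Br)CC1C[C@]2(COC1=O)[C@@H](O[Si](CC)(CC)CC)CCC(C)(C)[C@H]2CO[Si](c3ccccc3)(c3ccccc3)C(C)(C)C | intermediate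
12 | C8-phenylselanyl derivative of 11 (C8 epimers) | C=C(Br)CC1([Se]c4ccccc4)C[C@]2(COC1=O)[C@@H](O[Si](CC)(CC)CC)CCC(C)(C)[C@H]2CO[Si](c3ccccc3)(c3ccccc3)C(C)(C)C | intermediate
13 | C8=C9 unsaturated spiro-lactone, 2-bromoallyl on C8, O-1 triethylsilyl, O-6 tert-butyldiphenylsilyl | C=C(Br)CC1=C[C@]2(COC1=O)[C@@H](O[Si](CC)(CC)CC)CCC(C)(C)[C@H]2CO[Si](c3ccccc3)(c3ccccc3)C(C)(C)C | intermediate
14 | O-1 alcohol of 13 | C=C(Br)CC1=C[C@]2(COC1=O)[C@@H](O)CCC(C)(C)[C@H]2CO[Si](c3ccccc3)(c3ccccc3)C(C)(C)C | intermediate
15 | O-1 (E)-but-2-enoate of 14 | C=C(Br)CC1=C[C@]2(COC1=O)[C@@H](OC(=O)/C=C/C)CCC(C)(C)[C@H]2CO[Si](c3ccccc3)(c3ccccc3)C(C)(C)C | intermediate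
16 | O-1 1-(tert-butyldimethylsilyloxy)buta-1,3-dienyl ether (silyl dienolate of 15; ketene acetal isomers) | C=C(Br)CC1=C[C@]2(COC1=O)[C@@H](OC(O[Si](C)(C)C(C)(C)C)=CC=C)CCC(C)(C)[C@H]2CO[Si](c3ccccc3)(c3ccccc3)C(C)(C)C | intermediate
17 | Diels–Alder adduct: ring C cyclohexene with C11 as cyclic ketal carbon (O-1 bridge and O-silyl; either C11 configuration) | C=C(Br)C[C@]12CC=CC4(O[Si](C)(C)C(C)(C)C)[C@H]1[C@]3(COC2=O)[C@@H](O4)CCC(C)(C)[C@H]3CO[Si](c5ccccc5)(c5ccccc5)C(C)(C)C | intermediate
18 | cyclohexenone diol: C11 ketone, C12=C13, C8 quaternary (C7 lactone, C14, 2-bromoallyl), free O-1 and O-6 alcohols; C8, C9, C10, C1, C5 as in the target | C=C(Br)C[C@]12CC=CC(=O)[C@H]1[C@]3(COC2=O)[C@@H](O)CCC(C)(C)[C@H]3CO | intermediate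
19 | O-1,O-6-diacetate of 18 | C=C(Br)C[C@]12CC=CC(=O)[C@H]1[C@]3(COC2=O)[C@@H](OC(C)=O)CCC(C)(C)[C@H]3COC(C)=O | intermediate
20 | 1,6-diacetoxy-11-oxo-6,7-seco-ent-kaur-16-ene 7,20-lactone (C15H2) | C=C1C[C@]23C[C@H]1CC(=O)[C@H]2[C@]1(COC3=O)[C@@H](OC(C)=O)CCC(C)(C)[C@H]1COC(C)=O | intermediate
21 | 11β-alcohol of 20 (15-deoxo-Rabdosin B) | C=C1C[C@]23C[C@H]1C[C@H](O)[C@H]2[C@]1(COC3=O)[C@@H](OC(C)=O)CCC(C)(C)[C@H]1COC(C)=O | intermediate
22 | 15-hydroxy derivative of 21 (C15 epimers) | C=C1C(O)[C@]23C[C@H]1C[C@H](O)[C@H]2[C@]1(COC3=O)[C@@H](OC(C)=O)CCC(C)(C)[C@H]1COC(C)=O | intermediate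
23 | Rabdosin B (1S,5R,8S,9S,10R,11S,13S) | C=C1C(=O)[C@]23C[C@H]1C[C@H](O)[C@H]2[C@]1(COC3=O)[C@@H](OC(C)=O)CCC(C)(C)[C@H]1COC(C)=O | target

**Step count.** 17 steps in total; the longest linear sequence is 17 steps (from 1).

**Three steps most likely to fail**

Step 12 (key step). What may go wrong: the silyl dienolate may be consumed by intramolecular Mukaiyama–Michael attack through C12 or by silyl migration faster than it cyclises, or cyclisation may be too slow because the tether forces the electron-rich diene terminus onto the beta-carbon against its electronic preference. Fallback: the tether is changed from a ketene acetal to a silicon acetal. Setting out from alcohol 14, crotonaldehyde is converted with iPr2SiCl2 and Et3N into the chloro(dienyloxy)silane and joined to O-1 (imidazole) to give the O-1 (buta-1,3-dienyloxy)diisopropylsilyl ether F1. Heating in toluene at 160–180 °C would effect the silicon-tethered intramolecular Diels–Alder reaction, again confined to the C1 face, giving the seven-membered siladioxane adduct F2. HF·pyridine then removes both silicon groups to give the 1,6,11-triol F3, and MnO2 oxidises only the allylic C11 alcohol, which returns the route to enone diol 18.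

Step 1. What may go wrong: addition at the neopentyl beta-carbon next to the gem-dimethyl group may be slow, so that 1,2-addition competes or the enantioselectivity is low with this alpha-silyl Grignard reagent.

Step 15. What may go wrong: poor facial selectivity or formation of the wrong C11 epimer, because the ketone face syn to C10 is screened by ring A and ring C may not adopt the assumed boat. Fallback: the configuration is corrected by inversion instead of being set in the reduction. Setting out from ketone 20, NaBH4 reduction from the open face would give the 11α-alcohol F4. Mitsunobu inversion with chloroacetic acid (PPh3, DIAD) gives the 11β-chloroacetate F5. Thiourea with NaHCO3 in ethanol removes the chloroacetyl group selectively in the presence of the two acetates and returns the route to 11β-alcohol 21.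

**Further compounds**

F1 | step 12 | O-1 (E)-(buta-1,3-dienyloxy)diisopropylsilyl ether of 14 | C=C(Br)CC1=C[C@]2(COC1=O)[C@@H](O[Si](C(C)C)(C(C)C)O/C=C/C=C)CCC(C)(C)[C@H]2CO[Si](c3ccccc3)(c3ccccc3)C(C)(C)C
F2 | step 12 | silicon-tethered Diels–Alder adduct (O-1–Si–O-11 bridge, ring C cyclohexene) | C=C(Br)C[C@]12CC=CC4[C@H]1[C@]3(COC2=O)[C@@H](O[Si](C(C)C)(C(C)C)O4)CCC(C)(C)[C@H]3CO[Si](c5ccccc5)(c5ccccc5)C(C)(C)C
F3 | step 12 | 1,6,11-triol with C12=C13 (allylic C11 alcohol) | C=C(Br)C[C@]12CC=CC(O)[C@H]1[C@]3(COC2=O)[C@@H](O)CCC(C)(C)[C@H]3CO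
F4 | step 15 | 11α-alcohol (C11 epimer of 21) | C=C1C[C@]23C[C@H]1C[C@@H](O)[C@H]2[C@]1(COC3=O)[C@@H](OC(C)=O)CCC(C)(C)[C@H]1COC(C)=O
F5 | step 15 | 11β-chloroacetate of 21 | C=C1C[C@]23C[C@H]1C[C@H](OC(=O)CCl)[C@H]2[C@]1(COC3=O)[C@@H](OC(C)=O)CCC(C)(C)[C@H]1COC(C)=O
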